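## Compound numbers and locants

Compound numbers used throughout: **1** 2‑methylresorcinol; **2** 3‑methoxy‑2‑methylphenol; **3** 2‑methoxy‑3‑methyl‑1,4‑benzoquinone; **4** the triacetate; **5** the transient triol; **6** the tris(benzyl) ether; **7** the aryl bromide; **8** allyl bromide; **9** the transient aryllithium; **10** the allylarene; **11** 1,10‑undecadiene; **12** the bis‑aryl diene; **13** the transient bis(triol); **14** the target.

Ring locants are those of the quinone ring of 14 and are used for every ring‑containing intermediate: C1 and C4 are the carbonyl carbons, C2 bears OH, C3 the chain, C5 the OCH3, C6 the CH3. Chain atoms are C1′ to C13′.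

## Analysis of the target

The target 14 (C29H40O8) consists of two identical 2‑hydroxy‑5‑methoxy‑6‑methyl‑1,4‑benzoquinone rings joined through C3 by an unbranched, saturated thirteen‑carbon chain, so every ring operation can be run on both halves at once. There is no stereocentre and no ring fusion; the only stereochemical element on the way is the geometry of two transient alkenes, and it is erased. Each ring is fully substituted: going round from C3 the order is C2(OH), C1(=O), C6(CH3), C5(OCH3), C4(=O), so four oxygens in three different states must stand in a fixed relation to the methyl group and the chain. The hydroxyquinones are the sensitive groups: they are acidic vinylogous acids, Michael acceptors and chelators, are easily reduced, and their C5 methyl ether is a vinylogous ester that acid or base can exchange, so they should appear only in the last operation. The synthesis is hard for two reasons: a hexasubstituted arene must be assembled in which the C2 oxygen can be told apart from the C5 oxygen, and two such crowded rings must be attached to a long chain without mono/bis mixtures that differ only in chain length. The strategy rests on the fact that C1′ to C13′ carries no functional group. The C2′–C3′ and C11′–C12′ bonds can therefore exist for a while as alkenes made by metathesis, with C1′/C2′ and C12′/C13′ coming from ring‑bound allyl groups and C3′ to C11′ from a commercial α,ω‑diene. A second feature supports this: the oxygens at C1, C2 and C4 can carry one and the same benzyl group, because once they are freed beside the C5 methyl ether the only p‑quinone that can form is the target.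

## Retrosynthetic reasoning

**14 to 13 to 12.** No skeletal bond is cut. The quinone is taken back to the bis(benzene‑1,2,4‑triol) 13, which oxidises in air, and 13 to the hexabenzyl ether 12 carrying two chain alkenes. One catalytic hydrogenation must then saturate both alkenes and cleave six O–benzyl bonds, which moves all sensitive functionality to the last flask.

**12 to 10 and 11.** The cut is made at C2′=C3′ and C11′=C12′. These positions are chosen because the ring‑bound partner is then a simple allyl group and the reacting carbons lie two atoms away from the hexasubstituted ring. A cut at aryl–C1′ would need a two‑fold coupling at a carbon flanked by two ether groups and a C13 bifunctional chain that is not a bulk chemical. A cut at C1′–C2′ would need benzylic anion or halide chemistry on the crowded ring. The metathesis cut makes the route convergent and two‑directional, and takes the inner nine carbons from commercial 11. Forward, the reaction must favour cross‑ over self‑coupling at both ends of 11 and must not move the allyl double bond.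

**10 to 7 and 8 (via 9).** The aryl–C1′ bond is cut. The aryl carbon C3 becomes nucleophilic by halogen–lithium exchange and is allylated with 8 under copper mediation. A halogen at C3 is preferred to direct deprotonation, because exchange is faster than attack on the benzylic CH2 groups of the ethers.

**7 to 6.** The C3–Br bond is cut. C3 is the only unsubstituted position of the central ring of 6 and is activated by two ortho ether groups, so electrophilic bromination has one site to choose.

**6 to 4 (via 5).** The three O–benzyl bonds are cut. Benzyl is chosen because it survives organolithium and ruthenium chemistry and leaves in the same hydrogenation that saturates the chain. The triol 5 is air‑sensitive and is therefore kept as a transient between the triacetate 4 and the ether 6.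

**4 to 3.** The C2–O bond and the two O‑acetyl bonds are cut: a reductive acetoxylation of the quinone. This introduces the last ring oxygen and returns the ring to the arene oxidation level in one step. Forward, acetate must enter at C2 and not at C3.

**3 to 2 to 1.** The C4 oxygen is introduced by oxidising the phenol 2 at its free para position. The C5 methyl ether comes from monomethylation of the symmetric diol 1, which already holds C1–O, C6–CH3 and C5–O in the right order.

## Alternatives that were turned down

**Alternative 1:** Both rings are built from acyclic material. Each is cut at C2–C3 and C1–C6, which leads to the bis‑enone (4E,19E)‑tricosa‑4,19‑diene‑3,21‑dione A2 (about three steps from pentadecanedioic acid A1) and two molecules of dimethyl malonate A3.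
- Forward key step: under alkoxide base, A3 adds to each enone β‑carbon (Michael addition, C2–C3). The α‑carbon of each ethyl ketone then closes onto a malonate ester (Claisen‑type closure, C1–C6) to give the bis(cyclohexanedione) A4.
- For it: the annulation mirrors the biosynthesis of alkylresorcinols, needs no transition metal, buys the whole saturated C13 tether in one piece, and places the chain at C3 and the methyl at C6 without regiochemical doubt. On reliability of the key step and on ring regiochemistry it is at least as strong as the chosen strategy.
- Against it: A4 carries ring oxygen only at C1 and C5. After aromatisation to the bis(dihydroxybenzoate) A5, the C5 hydroxyl (para to the ester) can probably be methylated selectively because the C1 hydroxyl is hydrogen‑bonded. The ester carbon on C2 must still be exchanged for a hydroxyl (reduction, re‑oxidation, Dakin oxidation) and C4–H must be oxidised, all two‑fold and on increasingly air‑sensitive polyphenols.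
- Comparison: the count comes to roughly twelve or more steps against eight. The chosen strategy offers rings whose oxygenation is complete before the coupling, so that only one operation follows the key step.

**Alternative 2:** The chain is cut at C1′–C2′ and C12′–C13′. The ring is read as a p‑xylene (C6–CH3 para to C1′), giving the monomer 3,4,6‑trimethoxy‑2,5‑dimethylphenyl diethylcarbamate A6, with the carbamate on the future C2 oxygen, and 1,11‑dibromoundecane A7.
- Forward key step: a lithium amide at low temperature deprotonates the methyl group next to the carbamate, and two such benzyllithiums displace both bromides of A7 to give A8.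
- For it: the tether is formed saturated, so no hydrogenation and no benzyl groups are needed; A7 is commercial. The carbamate both directs the metalation and marks the one oxygen that must end as a free hydroxyl. On oxygen differentiation this plan is stronger than one that relies on quinone regiochemistry.
- Against it: A6 is a fully substituted benzene with four oxygens in two roles and two methyl groups, and its preparation would be longer and regiochemically harder than the six steps to 10. The laterally lithiated carbamate can transfer its carbamoyl group to carbon (anionic homo‑Fries shift) in competition with a slow SN2 reaction on a primary bromide. A two‑fold alkylation also gives mono/bis mixtures.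
- End game: oxidative demethylation at C1/C4 would give the bis(quinone) A9, from which a robust diethylcarbamate would have to be removed without exchanging the C5 vinylogous methyl ester. Removing it earlier would expose a phenol para to the C5 methoxy group and put that ether at risk in the oxidation.
- Comparison: the chosen strategy pays two extra hydrogen‑transfer events in its last step, but ends with neutral hydrogenolysis instead of a carbamate cleavage on a quinone.

**Alternative 3:** Each aromatic ring is cut at C4–C5 and traced to a four‑membered ring. C1 to C4 come from diisopropyl squarate A11. C5 and C6, with their methoxy and methyl groups, come from (E)‑(1‑methoxyprop‑1‑en‑2‑yl)lithium A12. The tether comes from the bis‑Grignard reagent of 1,13‑dibromotridecane A10. Two successive carbonyl additions to A11, separated by an acid‑induced rearrangement, would give the bis(4‑alkenyl‑4‑hydroxycyclobutenone) A13.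
- Forward key step: heating A13 near 140 °C opens each cyclobutenone to a dienylketene (4π electrocyclic opening), which closes by 6π electrocyclisation with formation of C4–C5 and tautomerises to the bis(hydroquinone) A14 (Moore rearrangement).
- For it: the order of additions to the squarate fixes the position of every substituent, so the ring pattern is beyond doubt, and here this plan is stronger than the chosen one. The chain is saturated throughout, and the isopropyl ether marks the C2 oxygen; its removal from A14 would give 13. The step count is comparable.
- Against it: A10 is not a bulk chemical and must first be turned into a bis‑organometallic reagent. A12 is only stable in the geometry with lithium and methoxy cis, otherwise it β‑eliminates. Three consecutive two‑directional steps on sensitive cyclobutenones multiply the mono/bis problem. The isopropyl ether must be cleaved with a boron halide beside a methyl ether on an oxidation‑prone hydroquinone.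
- Comparison: the chosen strategy keeps all ring chemistry on robust, storable arenes made by classical reactions and confines the two‑directional risk to one catalytic step that uses a cheap commercial diene.

Key step: step 7

Assumption: the alkenes of 12 are drawn E,E for definiteness; the chemistry does not depend on their geometry, because step 8 removes both double bonds.

## Route

Step 1
Reactants: 1 2‑methylresorcinol
Product: 2 3‑methoxy‑2‑methylphenol
Conditions: MeI (1.0 equiv), K2CO3, acetone, reflux
Reagents that add atoms: iodomethane, CI
Why: Williamson O‑methylation of one of two equivalent hydroxyl groups, so only the degree of alkylation is at stake; with one equivalent of MeI the monoether should be the main component, and unchanged 1 (recycled) and the neutral diether are removed by base extraction and chromatography.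

Step 2
Reactants: 2 3‑methoxy‑2‑methylphenol
Product: 3 2‑methoxy‑3‑methyl‑1,4‑benzoquinone
Conditions: (KSO3)2NO (2.2 equiv), KH2PO4, H2O–acetone, 0 °C to rt
Reagents that add atoms: potassium nitrosodisulfonate, [K+].[K+].[O]N(S(=O)(=O)[O-])S(=O)(=O)[O-]
Why: Teuber oxidation: one nitrosodisulfonate radical removes the phenolic hydrogen, a second couples at the free para carbon (C4), and loss of imidodisulfonate gives the p‑quinone; the para position is unsubstituted and more accessible than the ortho one, so the 1,4‑quinone is expected.

Step 3
Reactants: 3 2‑methoxy‑3‑methyl‑1,4‑benzoquinone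
Product: 4 5‑methoxy‑6‑methylbenzene‑1,2,4‑triyl triacetate
Conditions: Ac2O, H2SO4 (cat.), 0 °C to rt
Reagents that add atoms: acetic anhydride, CC(=O)OC(C)=O
Why: Thiele–Winter acetoxylation (acid‑promoted conjugate addition of acetate to the activated quinone, enolisation, O‑acetylation). The C5 methoxy group donates through C5=C6 into the C1 carbonyl and leaves the C4 carbonyl the better acceptor, so acetate should add at C2, the β‑carbon of the C4 enone, as is usual for nucleophiles adding to methoxy‑p‑benzoquinones.

Step 4
Reactants: 4 5‑methoxy‑6‑methylbenzene‑1,2,4‑triyl triacetate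
Product: 6 1,2,5‑tris(benzyloxy)‑4‑methoxy‑3‑methylbenzene, via 5‑methoxy‑6‑methylbenzene‑1,2,4‑triol 5 (not isolated)
Conditions: BnBr (4.5 equiv), K2CO3, MeOH–DMF (degassed), argon, 60 °C
Reagents that add atoms: benzyl bromide, BrCc1ccccc1
Why: Carbonate‑mediated methanolysis of the three aryl acetates releases phenoxides that are benzylated as they form (Williamson ether synthesis); keeping the electron‑rich triol 5 as a transient under argon avoids its autoxidation to a hydroxyquinone.

Step 5
Reactants: 6 1,2,5‑tris(benzyloxy)‑4‑methoxy‑3‑methylbenzene
Product: 7 1,2,4‑tris(benzyloxy)‑3‑bromo‑5‑methoxy‑6‑methylbenzene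
Conditions: NBS (1.05 equiv), MeCN, 0 °C to rt, dark
Reagents that add atoms: N‑bromosuccinimide, O=C1CCC(=O)N1Br
Why: Electrophilic aromatic bromination at C3, the only unsubstituted carbon of the central ring, activated by two ortho benzyloxy groups and the para methyl group; a polar solvent without light or initiator disfavours benzylic radical bromination, and the pendant phenyl rings are far less nucleophilic.

Step 6
Reactants: 7 1,2,4‑tris(benzyloxy)‑3‑bromo‑5‑methoxy‑6‑methylbenzene; 8 allyl bromide
Product: 10 1‑allyl‑2,3,6‑tris(benzyloxy)‑5‑methoxy‑4‑methylbenzene, via [2,3,6‑tris(benzyloxy)‑5‑methoxy‑4‑methylphenyl]lithium 9 (not isolated)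
Conditions: n‑BuLi (1.05 equiv), THF, −78 °C; CuBr·SMe2 (0.2 equiv), 8 (1.5 equiv), −78 to 0 °C
Reagents that add atoms: none
Why: Bromine–lithium exchange at −78 °C is faster than deprotonation of the benzylic OCH2 groups; the aryllithium then displaces bromide from 8 under copper catalysis (copper‑mediated allylation), and attack at either allyl terminus gives the same product.

Step 7
Reactants: 10 1‑allyl‑2,3,6‑tris(benzyloxy)‑5‑methoxy‑4‑methylbenzene (5 equiv); 11 1,10‑undecadiene (1 equiv)
Product: 12 (2E,11E)‑1,13‑bis[2,3,6‑tris(benzyloxy)‑5‑methoxy‑4‑methylphenyl]trideca‑2,11‑diene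
Conditions: (H2IMes)(PCy3)Cl2Ru=CHPh (second‑generation Grubbs catalyst, 5 mol %), 1,4‑benzoquinone (10 mol %), CH2Cl2, 40 °C, argon sweep, slow addition of 11
Reagents that add atoms: none
Why: The step is an olefin cross‑metathesis by the metallacyclobutane (Chauvin) mechanism: loss of PCy3 gives a 14‑electron ruthenium alkylidene, which adds a terminal alkene of 10 or 11 in a [2+2] cycloaddition, and cycloreversion of the ruthenacyclobutane exchanges the alkylidene halves while the ruthenium methylidene formed in each turnover gives off ethylene. The closest known reaction type is the cross‑metathesis of allylbenzenes with unhindered 1‑alkenes catalysed by N‑heterocyclic‑carbene ruthenium benzylidenes. No ring is closed and no stereocentre is formed; the new C2′=C3′ and C11′=C12′ bonds should be mainly E, and their geometry is irrelevant because step 8 hydrogenates both. The selectivity needed is cross‑ over self‑metathesis at both ends of 11; both partners are unhindered monosubstituted alkenes that homodimerise readily, so it is secured by stoichiometry and reversibility, not by a substrate bias: 10 is present at 2.5 equivalents per alkene of 11, 11 is added slowly so that diene–diene coupling stays rare, and every internal alkene formed (the self‑dimer of 10, oligomers of 11, the mono‑capped diene) is 1,2‑disubstituted, re‑enters the exchange and is funnelled to 12 as ethylene is swept out. The allyl double bond must also not migrate into conjugation, because a propenylarene would give a tether one carbon short; 1,4‑benzoquinone intercepts the ruthenium hydrides responsible, the temperature stays at 40 °C, and the two ortho benzyloxy groups would twist a propenyl group out of the ring plane, so migration gains little. The reacting CH=CH2 group is two atoms from the hexasubstituted ring and aryl ethers are poor ligands for ruthenium, so neither crowding nor chelation should slow the catalyst. Unreacted 10 and its self‑dimer are recovered by chromatography and returned to the next run, which makes the excess affordable.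

Step 8
Reactants: 12 (2E,11E)‑1,13‑bis[2,3,6‑tris(benzyloxy)‑5‑methoxy‑4‑methylphenyl]trideca‑2,11‑diene
Product: 14 3,3'‑(tridecane‑1,13‑diyl)bis(2‑hydroxy‑5‑methoxy‑6‑methylcyclohexa‑2,5‑diene‑1,4‑dione), via 3,3'‑(tridecane‑1,13‑diyl)bis(5‑methoxy‑6‑methylbenzene‑1,2,4‑triol) 13 (not isolated)
Conditions: H2 (1 atm), 10% Pd/C, EtOAc–MeOH, rt; filter under argon; then air, rt
Reagents that add atoms: none
Why: Heterogeneous hydrogenation saturates both disubstituted alkenes and hydrogenolysis cleaves all six benzylic C–O bonds while the aryl methyl ethers stay; once the catalyst is removed and air is admitted, each 1,2,4‑trihydroxyarene autoxidises to the 2‑hydroxy‑1,4‑benzoquinone. Because the C5 oxygen stays methylated, only the C1/C4 pair can become the quinone carbonyls, and the o‑quinone form is merely a tautomer of the same compound.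

## Compound list

1 | 2‑methylresorcinol (2‑methylbenzene‑1,3‑diol) | Cc1c(O)cccc1O | starting material
2 | 3‑methoxy‑2‑methylphenol | COc1cccc(O)c1C | intermediate
3 | 2‑methoxy‑3‑methyl‑1,4‑benzoquinone (2‑methoxy‑3‑methylcyclohexa‑2,5‑diene‑1,4‑dione) | COC1=C(C)C(=O)C=CC1=O | intermediate
4 | 5‑methoxy‑6‑methylbenzene‑1,2,4‑triyl triacetate | COc1c(C)c(OC(C)=O)c(OC(C)=O)cc1OC(C)=O | intermediate
5 | 5‑methoxy‑6‑methylbenzene‑1,2,4‑triol | COc1c(C)c(O)c(O)cc1O | intermediate (not isolated)
6 | 1,2,5‑tris(benzyloxy)‑4‑methoxy‑3‑methylbenzene | COc1c(C)c(OCc2ccccc2)c(OCc2ccccc2)cc1OCc1ccccc1 | intermediate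
7 | 1,2,4‑tris(benzyloxy)‑3‑bromo‑5‑methoxy‑6‑methylbenzene | COc1c(C)c(OCc2ccccc2)c(OCc2ccccc2)c(Br)c1OCc1ccccc1 | intermediate
8 | allyl bromide (3‑bromoprop‑1‑ene) | C=CCBr | starting material
9 | [2,3,6‑tris(benzyloxy)‑5‑methoxy‑4‑methylphenyl]lithium | [Li]c1c(OCc2ccccc2)c(OCc2ccccc2)c(C)c(OC)c1OCc1ccccc1 | intermediate (not isolated)
10 | 1‑allyl‑2,3,6‑tris(benzyloxy)‑5‑methoxy‑4‑methylbenzene | C=CCc1c(OCc2ccccc2)c(OCc2ccccc2)c(C)c(OC)c1OCc1ccccc1 | intermediate
11 | 1,10‑undecadiene (undeca‑1,10‑diene) | C=CCCCCCCCC=C | starting material
12 | (2E,11E)‑1,13‑bis[2,3,6‑tris(benzyloxy)‑5‑methoxy‑4‑methylphenyl]trideca‑2,11‑diene | COc1c(C)c(OCc2ccccc2)c(OCc2ccccc2)c(C/C=C/CCCCCCC/C=C/Cc2c(OCc3ccccc3)c(OCc3ccccc3)c(C)c(OC)c2OCc2ccccc2)c1OCc1ccccc1 | intermediate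
13 | 3,3'‑(tridecane‑1,13‑diyl)bis(5‑methoxy‑6‑methylbenzene‑1,2,4‑triol) | COc1c(C)c(O)c(O)c(CCCCCCCCCCCCCc2c(O)c(O)c(C)c(OC)c2O)c1O | intermediate (not isolated)
14 | 3,3'‑(tridecane‑1,13‑diyl)bis(2‑hydroxy‑5‑methoxy‑6‑methylcyclohexa‑2,5‑diene‑1,4‑dione) | COC1=C(C)C(=O)C(O)=C(CCCCCCCCCCCCCC2=C(O)C(=O)C(C)=C(OC)C2=O)C1=O | target

## Step count and least certain steps

Total: 8 steps. Longest linear sequence: 8 steps (1, 2, 3, 4, 6, 7, 10, 12, 14); 8 and 11 enter as purchased materials.

**Step 7 (key step).** The most likely failure is that the exchange stops at a statistical mixture. Incomplete capping of 11, diene–diene coupling and migration of the allyl double bond before metathesis would all give products that differ from 12 only in chain length and would be hard to remove after step 8. The fallback forms C3′–C4′ and C10′–C11′ by sp3–sp3 coupling instead.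
- It sets out from 10. Hydroboration with 9‑BBN and oxidative work‑up (NaOH, H2O2) should give 3‑[2,3,6‑tris(benzyloxy)‑5‑methoxy‑4‑methylphenyl]propan‑1‑ol F1.
- CBr4/PPh3 converts it to 1,2,4‑tris(benzyloxy)‑3‑(3‑bromopropyl)‑5‑methoxy‑6‑methylbenzene F2.
- Mg in THF gives {3‑[2,3,6‑tris(benzyloxy)‑5‑methoxy‑4‑methylphenyl]propyl}magnesium bromide F3.
- About 2.4 equivalents of F3 are coupled with 1,7‑dibromoheptane under Li2CuCl4 catalysis (THF, 0 °C), giving 1,13‑bis[2,3,6‑tris(benzyloxy)‑5‑methoxy‑4‑methylphenyl]tridecane F4 (3 + 7 + 3 carbons).
- Hydrogenolysis of F4 under the conditions of step 8 returns to the route at 13, which air converts to 14.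

**Step 3.** Acetate may add at C3 as well as at C2 if the electronic bias of the methoxy group is smaller than expected, and the acid may exchange the methoxy group for acetoxy; either process would carry a ring isomer through to the end. The fallback sets the oxygen pattern by halogenating the phenol instead of by quinone addition.
- It sets out from 2. Two equivalents of NBS in MeCN should brominate C2 and C4, which are ortho/para to both the hydroxyl and the methoxy group, and leave C3 (meta to both) free, giving 4,6‑dibromo‑3‑methoxy‑2‑methylphenol F5.
- Benzylation (BnBr, K2CO3, DMF) gives 2‑(benzyloxy)‑1,5‑dibromo‑4‑methoxy‑3‑methylbenzene F6.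
- A two‑fold palladium‑catalysed C–O coupling with benzyl alcohol (Pd2(dba)3, a bulky di‑tert‑butylbiarylphosphine such as RockPhos, Cs2CO3, toluene, 90 °C) returns to the route at 6. Steps 2 to 4 are bypassed.

**Step 4.** The transient triol 5, present as its phenoxides, may autoxidise before all three oxygens are benzylated, leading to quinone‑derived and partly benzylated material. The fallback accepts the oxidation and reverses it under control.
- It sets out from 4. Acid methanolysis (HCl, MeOH) followed by aeration should give the storable 2‑hydroxy‑5‑methoxy‑6‑methylcyclohexa‑2,5‑diene‑1,4‑dione F7.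
- Reductive benzylation under phase transfer (Na2S2O4, KOH, Bu4NBr, BnBr, THF–H2O, argon) regenerates the triol only in the presence of excess reductant and alkylating agent, and returns to the route at 6.

**Step 6.** The aryllithium 9 is flanked by two benzyloxy groups. If exchange or trapping is slow, proton transfer from an ortho OCH2Ph group (followed by Wittig rearrangement) or alkylation by the butyl bromide formed in the exchange can compete. The fallback avoids the organolithium: it sets out from 7 and uses a Stille coupling with allyltributylstannane (Pd2(dba)3, P(t‑Bu)3, CsF, dioxane, 80 to 100 °C) to reach 10 directly, with no new intermediate.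

## Further compounds

F1 | step 7 | 3‑[2,3,6‑tris(benzyloxy)‑5‑methoxy‑4‑methylphenyl]propan‑1‑ol | OCCCc1c(OCc2ccccc2)c(OCc2ccccc2)c(C)c(OC)c1OCc1ccccc1
F2 | step 7 | 1,2,4‑tris(benzyloxy)‑3‑(3‑bromopropyl)‑5‑methoxy‑6‑methylbenzene | BrCCCc1c(OCc2ccccc2)c(OCc2ccccc2)c(C)c(OC)c1OCc1ccccc1
F3 | step 7 | {3‑[2,3,6‑tris(benzyloxy)‑5‑methoxy‑4‑methylphenyl]propyl}magnesium bromide | Br[Mg]CCCc1c(OCc2ccccc2)c(OCc2ccccc2)c(C)c(OC)c1OCc1ccccc1
F4 | step 7 | 1,13‑bis[2,3,6‑tris(benzyloxy)‑5‑methoxy‑4‑methylphenyl]tridecane | COc1c(C)c(OCc2ccccc2)c(OCc2ccccc2)c(CCCCCCCCCCCCCc2c(OCc3ccccc3)c(OCc3ccccc3)c(C)c(OC)c2OCc2ccccc2)c1OCc1ccccc1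
F5 | step 3 | 4,6‑dibromo‑3‑methoxy‑2‑methylphenol | COc1c(Br)cc(Br)c(O)c1C
F6 | step 3 | 2‑(benzyloxy)‑1,5‑dibromo‑4‑methoxy‑3‑methylbenzene | COc1c(Br)cc(Br)c(OCc2ccccc2)c1C
F7 | step 4 | 2‑hydroxy‑5‑methoxy‑6‑methylcyclohexa‑2,5‑diene‑1,4‑dione | COC1=C(C)C(=O)C(O)=CC1=O
F0 | step 6 | none | none
A1 | alternative 1 | pentadecanedioic acid | OC(=O)CCCCCCCCCCCCCC(=O)O
A2 | alternative 1 | (4E,19E)‑tricosa‑4,19‑diene‑3,21‑dione | CCC(=O)/C=C/CCCCCCCCCCCCC/C=C/C(=O)CC
A3 | alternative 1 | dimethyl malonate | COC(=O)CC(=O)OC
A4 | alternative 1 | dimethyl 6,6'‑(tridecane‑1,13‑diyl)bis(3‑methyl‑2,4‑dioxocyclohexane‑1‑carboxylate) | COC(=O)C1C(CCCCCCCCCCCCCC2CC(=O)C(C)C(=O)C2C(=O)OC)CC(=O)C(C)C1=O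
A5 | alternative 1 | dimethyl 6,6'‑(tridecane‑1,13‑diyl)bis(2,4‑dihydroxy‑3‑methylbenzoate) | COC(=O)c1c(O)c(C)c(O)cc1CCCCCCCCCCCCCc1cc(O)c(C)c(O)c1C(=O)OC
A6 | alternative 2 | 3,4,6‑trimethoxy‑2,5‑dimethylphenyl diethylcarbamate | CCN(CC)C(=O)Oc1c(C)c(OC)c(OC)c(C)c1OC
A7 | alternative 2 | 1,11‑dibromoundecane | BrCCCCCCCCCCCBr
A8 | alternative 2 | tridecane‑1,13‑diylbis(3,4,6‑trimethoxy‑5‑methyl‑2,1‑phenylene) bis(diethylcarbamate) | CCN(CC)C(=O)Oc1c(CCCCCCCCCCCCCc2c(OC(=O)N(CC)CC)c(OC)c(C)c(OC)c2OC)c(OC)c(OC)c(C)c1OC
A9 | alternative 2 | tridecane‑1,13‑diylbis(4‑methoxy‑5‑methyl‑3,6‑dioxocyclohexa‑1,4‑diene‑2,1‑diyl) bis(diethylcarbamate) | CCN(CC)C(=O)OC1=C(CCCCCCCCCCCCCC2=C(OC(=O)N(CC)CC)C(=O)C(C)=C(OC)C2=O)C(=O)C(OC)=C(C)C1=O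
A10 | alternative 3 | 1,13‑dibromotridecane | BrCCCCCCCCCCCCCBr
A11 | alternative 3 | diisopropyl squarate (3,4‑diisopropoxycyclobut‑3‑ene‑1,2‑dione) | CC(C)OC1=C(OC(C)C)C(=O)C1=O
A12 | alternative 3 | (E)‑(1‑methoxyprop‑1‑en‑2‑yl)lithium (lithium and methoxy cis) | [Li]/C(C)=C\OC
A13 | alternative 3 | 2,2'‑(tridecane‑1,13‑diyl)bis{4‑hydroxy‑3‑isopropoxy‑4‑[(Z)‑1‑methoxyprop‑1‑en‑2‑yl]cyclobut‑2‑en‑1‑one} (mixture of diastereomers at the carbinol carbons) | CO/C=C(/C)C1(O)C(OC(C)C)=C(CCCCCCCCCCCCCC2=C(OC(C)C)C(O)(/C(C)=C\OC)C2=O)C1=O
A14 | alternative 3 | 3,3'‑(tridecane‑1,13‑diyl)bis(2‑isopropoxy‑5‑methoxy‑6‑methylbenzene‑1,4‑diol) | COc1c(C)c(O)c(OC(C)C)c(CCCCCCCCCCCCCc2c(OC(C)C)c(O)c(C)c(OC)c2O)c1O
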